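Number the heptanoid chain C1–C7 from styryl ring A. The route rests on cutting the C6–C7 bond and hiding C3–C6 as C6, C5, C4 and C3 of a 4-hydroxy-2-pyrone ring, whose lactone carbon C2 is a disposable carboxyl. The key step exploits pyrone C3, the enolic carbon between C4–OH and the C2 carbonyl. In one flask C3 condenses with the aldehyde carbon of vanillin (future C7, bearing ring B), and a dihydropyridine reduces the alkylidene formed. Both phenols stay free and the C1=C2 alkene stays intact. The precursor is (E)-6-(4-hydroxy-3-methoxystyryl)-4-hydroxy-2-pyrone, made from ferulic acid. Hot water finally opens the lactone and CO2 leaves.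

Key step: step 5

Assumption: the target is drawn as one chelated enol of a β-diketone whose tautomers interconvert rapidly. The Z geometry of the enol double bond is therefore set at equilibrium by the intramolecular hydrogen bond. The only geometry the route has to carry is the E C1=C2 alkene, which comes from ferulic acid.

Remark: the pyrone is assembled from acetone-masked acetoacetate (a dioxinone), so ring closure needs only heat and no base. The ring A phenol is masked only for the enolate acylation. Styrylpyrones and curcuminoids are sensitive to light and air, so steps 3–6 are run under inert gas with light excluded.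

Step 1
Reactants: 1 ferulic acid [(E)-3-(4-hydroxy-3-methoxyphenyl)acrylic acid]
Product: 3 (E)-3-[4-(tert-butyldimethylsilyloxy)-3-methoxyphenyl]acrylic acid, via bis-silylated ferulate 2 (not isolated)
Conditions: TBSCl (2.4 equiv), imidazole (5 equiv), DMF, rt; then AcOH/THF/H2O, rt
Reagents that add atoms: tert-butyldimethylsilyl chloride, CC(C)(C)[Si](C)(C)Cl
Why: Standard imidazole-promoted silylation caps the phenol and the acid, and the silyl ester, far more labile than the acid-tolerant aryl silyl ether, is then hydrolysed selectively by dilute aqueous acetic acid, leaving the E-alkene untouched.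

Step 2
Reactants: 3 (E)-3-[4-(tert-butyldimethylsilyloxy)-3-methoxyphenyl]acrylic acid; 4 2,2,6-trimethyl-4H-1,3-dioxin-4-one
Product: 7 6-[(E)-4-[4-(tert-butyldimethylsilyloxy)-3-methoxyphenyl]-2-oxobut-3-en-1-yl]-2,2-dimethyl-4H-1,3-dioxin-4-one, via acyl imidazolide 5 (not isolated), via lithium dienolate 6 (not isolated)
Conditions: 3, CDI (1.1 equiv), THF, rt; separately 4 (3.3 equiv), LiN(iPr)2 (3.3 equiv), THF, −78 °C; 5 added to 6, −78 °C; AcOH quench
Reagents that add atoms: 1,1'-carbonyldiimidazole, O=C(n1ccnc1)n1ccnc1 (imidazolyl group of 5 only); LiN(iPr)2, [Li+].CC(C)[N-]C(C)C (lithium of 6 only); product 7 holds atoms of 3 and 4 alone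
Why: Crossed vinylogous Claisen acylation: the lithium dienolate 6 attacks the acyl imidazolide 5 through its γ-carbon, 1,2-attack being favoured over conjugate addition by the hard lithium enolate, the low temperature and the electron-rich β-aryl group, while the surplus of 6 absorbs the imidazole N–H and the acidic methylene of 7.

Step 3
Reactants: 7 the keto-dioxinone from step 2
Product: 9 6-[(E)-4-(tert-butyldimethylsilyloxy)-3-methoxystyryl]-4-hydroxy-2H-pyran-2-one, via acylketene 8 (not isolated)
Conditions: toluene (0.02 M), reflux, N2, dark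
Reagents that add atoms: none
Why: Thermal retro-hetero-Diels–Alder cleavage of the dioxinone expels acetone, and the acylketene 8 is trapped intramolecularly by the enol oxygen of the styryl ketone to close the six-membered lactone, a neutral and well-used route to 6-substituted 4-hydroxy-2-pyrones that touches neither the silyl ether nor the E-alkene.

Step 4
Reactants: 9 6-[(E)-4-(tert-butyldimethylsilyloxy)-3-methoxystyryl]-4-hydroxy-2H-pyran-2-one
Product: 10 4-hydroxy-6-[(E)-4-hydroxy-3-methoxystyryl]-2H-pyran-2-one
Conditions: KHF2 (2.5 equiv), MeOH/THF, rt; dilute aqueous acid work-up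
Reagents that add atoms: none
Why: Fluoride-induced desilylation driven by the strong Si–F bond: bifluoride removes phenolic TBS ethers at room temperature in a slightly acidic medium in which the pyrone ring and the styryl alkene are inert.

Step 5
Reactants: 10 4-hydroxy-6-[(E)-4-hydroxy-3-methoxystyryl]-2H-pyran-2-one; 11 vanillin; 12 Hantzsch ester (diethyl 2,6-dimethyl-1,4-dihydropyridine-3,5-dicarboxylate)
Product: 15 4-hydroxy-3-(4-hydroxy-3-methoxybenzyl)-6-[(E)-4-hydroxy-3-methoxystyryl]-2H-pyran-2-one, via proline iminium ion 13 (not isolated), via alkylidene pyrandione 14 (not isolated)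
Conditions: L-proline (20 mol %), 11 (1.1 equiv), 12 (1.2 equiv), 10 added in portions, EtOH/THF, 25 → 50 °C, N2, dark
Reagents that add atoms: L-proline, OC(=O)[C@@H]1CCCN1 (held in 13 only and released again); product 15 holds atoms of 10 and 11 plus hydrogen from 12
Why: L-Proline converts vanillin into iminium ion 13, pyrone C3 of 10 adds to it and proline is expelled to give the alkylidene pyrandione 14 (Knoevenagel condensation); 14 is a doubly activated, quinone-methide-like acceptor that takes a hydride from C4 of 12 at its exocyclic carbon, and protonation of the pyronate restores the 4-hydroxy-2-pyrone in 15. The closest known reaction type is the amino-acid-catalysed three-component reductive alkylation of cyclic 1,3-dicarbonyl CH-acids, which is established for 4-hydroxy-6-methyl-2-pyrone and 4-hydroxycoumarin with aromatic aldehydes. No ring is closed and no stereocentre is created; the single new skeletal bond is C6–C7 of the target (pyrone C3 to the former aldehyde carbon). Attack at C3 rather than C5 follows from C3 being the central carbon of the masked β-keto lactone, flanked by C4–OH and C2=O, whereas C5 is only a vinylogous position. Mono-alkylation requires hydride transfer to outrun Michael addition of a second pyrone to 14, and the slight excess of 12, the portionwise addition of 10 and the amine-catalysed reversibility of any bis-adduct should all drain material into 15 because the reduction is irreversible. The C1=C2 styryl alkene, conjugated to an electron-rich arene and an enol lactone, is far too poor an acceptor for a dihydropyridine, and the near-neutral medium makes phenol protection unnecessary.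

Step 6
Reactants: 15 4-hydroxy-3-(4-hydroxy-3-methoxybenzyl)-6-[(E)-4-hydroxy-3-methoxystyryl]-2H-pyran-2-one
Product: 17 dihydrocurcumin (4Z,6E)-5-hydroxy-1,7-bis(4-hydroxy-3-methoxyphenyl)hepta-4,6-dien-3-one, via dioxo acid 16 (not isolated)
Conditions: degassed 1,4-dioxane/H2O (1:2), no added acid or base, sealed tube, 100–105 °C, Ar, dark
Reagents that add atoms: water, O
Why: Hydrolytic lactone opening followed by β-keto acid decarboxylation, the pathway by which triacetic acid lactone gives acetylacetone in hot water: the un-ionised pyrone reacts through its 2,4-dione tautomer, water cleaves the ring to 16, CO2 is lost through the usual cyclic transition state, and the diketone settles as the hydrogen-bonded Z-enol, while the absence of added acid, base and oxygen spares the E-enone and the phenols.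

Compound list
1 | ferulic acid | COc1cc(/C=C/C(=O)O)ccc1O | starting material
2 | tert-butyldimethylsilyl (E)-3-[4-(tert-butyldimethylsilyloxy)-3-methoxyphenyl]acrylate | COc1cc(/C=C/C(=O)O[Si](C)(C)C(C)(C)C)ccc1O[Si](C)(C)C(C)(C)C | intermediate
3 | (E)-3-[4-(tert-butyldimethylsilyloxy)-3-methoxyphenyl]acrylic acid | COc1cc(/C=C/C(=O)O)ccc1O[Si](C)(C)C(C)(C)C | intermediate
4 | 2,2,6-trimethyl-4H-1,3-dioxin-4-one | CC1=CC(=O)OC(C)(C)O1 | starting material
5 | (E)-3-[4-(tert-butyldimethylsilyloxy)-3-methoxyphenyl]-1-(imidazol-1-yl)prop-2-en-1-one | COc1cc(/C=C/C(=O)n2ccnc2)ccc1O[Si](C)(C)C(C)(C)C | intermediate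
6 | lithium 2,2-dimethyl-6-methylidene-6H-1,3-dioxin-4-olate | [Li+].C=C1C=C([O-])OC(C)(C)O1 | intermediate
7 | 6-[(E)-4-[4-(tert-butyldimethylsilyloxy)-3-methoxyphenyl]-2-oxobut-3-en-1-yl]-2,2-dimethyl-4H-1,3-dioxin-4-one | COc1cc(/C=C/C(=O)CC2=CC(=O)OC(C)(C)O2)ccc1O[Si](C)(C)C(C)(C)C | intermediate
8 | (E)-7-[4-(tert-butyldimethylsilyloxy)-3-methoxyphenyl]hepta-1,6-diene-1,3,5-trione (acylketene) | COc1cc(/C=C/C(=O)CC(=O)C=C=O)ccc1O[Si](C)(C)C(C)(C)C | intermediate
9 | 6-[(E)-4-(tert-butyldimethylsilyloxy)-3-methoxystyryl]-4-hydroxy-2H-pyran-2-one | COc1cc(/C=C/c2cc(O)cc(=O)o2)ccc1O[Si](C)(C)C(C)(C)C | intermediate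
10 | 4-hydroxy-6-[(E)-4-hydroxy-3-methoxystyryl]-2H-pyran-2-one | COc1cc(/C=C/c2cc(O)cc(=O)o2)ccc1O | intermediate
11 | vanillin | COc1cc(C=O)ccc1O | starting material
12 | Hantzsch ester, diethyl 2,6-dimethyl-1,4-dihydropyridine-3,5-dicarboxylate | CCOC(=O)C1=C(C)NC(C)=C(C(=O)OCC)C1 | starting material
13 | (S)-1-(4-hydroxy-3-methoxybenzylidene)pyrrolidinium-2-carboxylate (C=N geometry undefined) | COc1cc(C=[N+]2CCC[C@H]2C(=O)[O-])ccc1O | intermediate
14 | 3-(4-hydroxy-3-methoxybenzylidene)-6-[(E)-4-hydroxy-3-methoxystyryl]-2H-pyran-2,4(3H)-dione (exocyclic geometry undefined) | COc1cc(/C=C/C2=CC(=O)C(=Cc3ccc(O)c(OC)c3)C(=O)O2)ccc1O | intermediate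
15 | 4-hydroxy-3-(4-hydroxy-3-methoxybenzyl)-6-[(E)-4-hydroxy-3-methoxystyryl]-2H-pyran-2-one | COc1cc(/C=C/c2cc(O)c(Cc3ccc(O)c(OC)c3)c(=O)o2)ccc1O | intermediate
16 | (E)-2-(4-hydroxy-3-methoxybenzyl)-7-(4-hydroxy-3-methoxyphenyl)-3,5-dioxohept-6-enoic acid (racemic at C2) | COc1cc(/C=C/C(=O)CC(=O)C(Cc2ccc(O)c(OC)c2)C(=O)O)ccc1O | intermediate
17 | dihydrocurcumin, (4Z,6E)-5-hydroxy-1,7-bis(4-hydroxy-3-methoxyphenyl)hepta-4,6-dien-3-one | COc1cc(/C=C/C(O)=C/C(=O)CCc2ccc(O)c(OC)c2)ccc1O | target

Total step count: 6. Longest linear sequence: 6 steps (1 → 3 → 7 → 9 → 10 → 15 → 17).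

Steps most likely to fail

1. Step 5.
- **Risk:** the electron-rich aldehyde may condense sluggishly. The push–pull alkylidene may also be captured by a second pyrone faster than it accepts hydride, which stalls material as a bis-adduct.
- **Fallback, from 10 back to 15:** the reductive coupling is replaced by a redox-neutral dehydrative benzylation. Commercial vanillyl alcohol (COc1cc(CO)ccc1O) is added slowly to 10 with catalytic TsOH·H2O in dioxane at 60–80 °C. It ionises to 2-methoxy-4-methylidenecyclohexa-2,5-dien-1-one F1, the para-quinone methide, which pyrone C3 traps to give 15 directly.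
- **Basis:** acid-catalysed C3-benzylation of 4-hydroxy-2-pyrones and 4-hydroxycoumarins with electron-rich benzylic alcohols is established. No alkylidene pyrandione is present, so the bis-pyrone pathway is removed.

2. Step 6.
- **Risk:** lactone hydrolysis may be too slow at the temperature the product tolerates. Retro-Claisen or retro-aldol fragmentation, oxa-Michael cyclisation of the enol onto the enone, or air oxidation could then compete.
- **Fallback, from 15 back to 17:** the ring is opened by alkoxide instead of hot water. Excess Mg(OMe)2 in MeOH at reflux methanolyses the lactone, with the magnesium chelate shielding the diketone. This gives methyl (E)-2-(4-hydroxy-3-methoxybenzyl)-7-(4-hydroxy-3-methoxyphenyl)-3,5-dioxohept-6-enoate F2.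
- **Completion:** LiOH in degassed THF/H2O at 0–25 °C followed by acidification to pH 3 gives acid 16, which loses CO2 at or slightly above room temperature to give 17.

3. Step 2.
- **Risk:** proton transfer may quench the dienolate, and conjugate addition, O-acylation or double acylation may lower conversion to the γ-acylated product.
- **Fallback, from 5 (made from 3 as before) back to 9:** methyl acetoacetate is treated with NaH and then n-BuLi in THF at 0 °C to form the sodium lithium dianion of methyl acetoacetate F3. At −78 °C, 5 acylates F3 at its terminal carbon to give methyl (E)-7-[4-(tert-butyldimethylsilyloxy)-3-methoxyphenyl]-3,5-dioxohept-6-enoate F4.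
- **Completion:** DBU in dry toluene at reflux lactonises this 3,5-dioxo ester with loss of methanol, giving 9 and bypassing 7 and step 3.

Further compounds
F1 | step 5 | 2-methoxy-4-methylidenecyclohexa-2,5-dien-1-one | COC1=CC(=C)C=CC1=O
F2 | step 6 | methyl (E)-2-(4-hydroxy-3-methoxybenzyl)-7-(4-hydroxy-3-methoxyphenyl)-3,5-dioxohept-6-enoate | COC(=O)C(Cc1ccc(O)c(OC)c1)C(=O)CC(=O)/C=C/c1ccc(O)c(OC)c1
F3 | step 2 | sodium lithium dianion of methyl acetoacetate | [Na+].[Li+].C=C([O-])C=C([O-])OC
F4 | step 2 | methyl (E)-7-[4-(tert-butyldimethylsilyloxy)-3-methoxyphenyl]-3,5-dioxohept-6-enoate | COC(=O)CC(=O)CC(=O)/C=C/c1ccc(O[Si](C)(C)C(C)(C)C)c(OC)c1
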